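**Assumptions:** Diplotrin B (3'-hydroxy-3,7,8,4'-tetramethoxyflavone) has no stereocentres, so "single enantiomer" needs no stereocontrol. Transient organometallics and salts (ArLi, ArZnCl, the sodium phenoxide) are described in the steps but not numbered.

## Retrosynthetic overview

1. Avoided: the usual chalcone / Algar–Flynn–Oyamada / 3-O-methylation route (and Baker–Venkataraman). Here ring B is attached last to a finished A/C core.
2. Key disconnection C2–C1': C2–H zincation of 3,7,8-trimethoxychromone, then Negishi coupling with unprotected 5-bromo-2-methoxyphenol (as its phenoxide), so no protecting groups are used.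
3. Chromone core: enaminone annulation of a 2-hydroxy-ω-methoxyacetophenone, so the 3-OMe is carried in from the start and no C3 oxidation is needed.
4. The ω-methoxy ketone: directed ortho-lithiation of 1,2,3-trimethoxybenzene with Weinreb acylation, then chelation-controlled mono-demethylation.
5. Ring order: A (purchased) → C (step 3) → B attached by cross-coupling (step 4).

## Route

**Step 1**
Reactants: 1 (1,2,3-trimethoxybenzene); 2 (N,2-dimethoxy-N-methylacetamide, the Weinreb amide of methoxyacetic acid)
Product: 3, 2-methoxy-1-(2,3,4-trimethoxyphenyl)ethan-1-one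
Conditions: n-BuLi (1.1 equiv), TMEDA, THF, 0 °C → rt; then 2, −78 → 0 °C; aq. NH4Cl
Reagents that add atoms: none beyond reactant 2 (supplies MeOCH2C(=O)–)
Why: Methoxy-directed ortho-lithiation of the symmetric arene can only occur at the equivalent C4/C6 positions, and the aryllithium adds once to the chelating Weinreb amide (Weinreb ketone synthesis); no stereocentre is formed.

**Step 2**
Reactants: 3
Product: 4, 1-(2-hydroxy-3,4-dimethoxyphenyl)-2-methoxyethan-1-one
Conditions: BCl3 (1.1 equiv, 1 M in CH2Cl2), CH2Cl2, −78 → 0 °C; aq. HCl/MeOH quench
Reagents that add atoms: none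
Why: BCl3 bound to the ketone carbonyl cleaves only the ortho OMe through a six-membered O–B–O chelate (chelation-controlled ortho-demethylation), leaving the 3-OMe, 4-OMe and aliphatic OMe intact at ≤0 °C with one equivalent.

**Step 3**
Reactants: 4; 5 (N,N-dimethylformamide dimethyl acetal, DMF-DMA)
Product: 7, 3,7,8-trimethoxy-4H-chromen-4-one, via enaminone 6 (3-(dimethylamino)-1-(2-hydroxy-3,4-dimethoxyphenyl)-2-methoxyprop-2-en-1-one, not isolated, alkene geometry inconsequential)
Conditions: DMF-DMA (3 equiv), PhMe, 100 °C; concentrate; then conc. HCl, CH2Cl2, 40 °C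
Reagents that add atoms: DMF-DMA, COC(OC)N(C)C (supplies the C2–H carbon)
Why: DMF-DMA condenses at the α-CH2 to give enaminone 6, and acid triggers phenol oxa-Michael addition with loss of HNMe2 (enaminone chromone annulation), which places the pre-installed OMe at C3.

**Step 4 (key step)**
Reactants: 7 (1.2 equiv); 8 (5-bromo-2-methoxyphenol, 1.0 equiv)
Product: 9, diplotrin B, 2-(3-hydroxy-4-methoxyphenyl)-3,7,8-trimethoxy-4H-chromen-4-one
Conditions: 7, TMPZnCl·LiCl (1.3 equiv), THF, 25 °C, 1–2 h; then sodium phenoxide of 8 (8 + NaH 1.05 equiv, THF, 0 °C), Pd(OAc)2 (2 mol %), SPhos (4 mol %), 50 °C; aq. NH4Cl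
Reagents that add atoms: none (the aryl unit comes from reactant 8)
Why: With C3 blocked, the only vinylic C–H is C2, flanked by the ring oxygen and the coordinating 3-OMe, so the hindered zinc amide gives a 2-chromonylzinc that tolerates the C4 ketone; Pd/SPhos Negishi coupling with the bromophenoxide (pre-deprotonated so it cannot protonate the C–Zn bond) forms C2–C1' and work-up releases the free 3'-OH (directed TMP-zincation / Negishi cross-coupling; the 3-methoxychromone substrate and phenoxide partner are untested extensions of this known reaction type; no stereocentre).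

## Compound list

1 | 1,2,3-trimethoxybenzene | COc1cccc(OC)c1OC | starting material
2 | N,2-dimethoxy-N-methylacetamide | COCC(=O)N(C)OC | starting material
3 | 2-methoxy-1-(2,3,4-trimethoxyphenyl)ethan-1-one | COCC(=O)c1ccc(OC)c(OC)c1OC | intermediate
4 | 1-(2-hydroxy-3,4-dimethoxyphenyl)-2-methoxyethan-1-one | COCC(=O)c1ccc(OC)c(OC)c1O | intermediate
5 | N,N-dimethylformamide dimethyl acetal | COC(OC)N(C)C | starting material (reagent supplying C2)
6 | 3-(dimethylamino)-1-(2-hydroxy-3,4-dimethoxyphenyl)-2-methoxyprop-2-en-1-one | CN(C)C=C(OC)C(=O)c1ccc(OC)c(OC)c1O | intermediate (not isolated)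
7 | 3,7,8-trimethoxy-4H-chromen-4-one | COc1ccc2c(c1OC)occ(OC)c2=O | intermediate
8 | 5-bromo-2-methoxyphenol | COc1ccc(Br)cc1O | starting material
9 | diplotrin B (achiral) | COc1ccc(-c2oc3c(OC)c(OC)ccc3c(=O)c2OC)cc1O | target

## Summary

Total steps: 4 (steps 3 and 4 are each one-pot, two-stage operations). Longest linear sequence: 4 (1 → 3 → 4 → 7 → 9). No protecting groups.

Steps most likely to fail, with fallbacks:

1. **Step 4** (C2 zincation of the 3-methoxychromone and coupling with an unprotected bromophenoxide). Fallback: abandon C–H metalation and close ring C after attaching ring B. Condense ketone 4 with 3-(benzyloxy)-4-methoxybenzaldehyde to the α-methoxychalcone, cyclize oxidatively with I2/DMSO to the 3-methoxyflavone, then remove the benzyl group with H2, Pd/C.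
2. **Step 2** (BCl3 could also cleave the α-OMe or over-demethylate to the catechol). Fallback: avoid demethylation altogether. Start from 2,3-dimethoxyphenol MOM ether, use OMOM-directed ortho-lithiation and acylation with 2, then remove the MOM group with HCl/MeOH to reach 4.
3. **Step 3** (sluggish condensation at the weakly acidic α-methoxy CH2, or phenol O-methylation by DMF-DMA). Fallback: install the C3 oxygen after ring formation. Make 7,8-dimethoxychromone from commercial 2'-hydroxy-3',4'-dimethoxyacetophenone (DMF-DMA, then HCl), epoxidize C2=C3 with DMDO, rearrange with acid to the 3-hydroxychromone, and O-methylate (MeI, K2CO3) to give 7.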